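**Retrosynthetic overview**
1. Target 22 ⇐ acetonide hydrolysis of 21 ⇐ O‑7 benzoylation of 20 ⇐ PMB removal from 19 ⇐ β‑3,4‑epoxide 18, opened by benzoate with inversion at the allylic carbon C3.
2. Key disconnection: the C3–C4 bond (and the C3–O bond of the oxirane) of 18 ⇒ an open‑chain (Z)‑allylic sulfonium ylide bearing an aldehyde, made from bromo aldehyde 14; one operation closes the cyclohexene ring and the oxirane ring and sets C3 and C4.
3. Enabling feature: the trans C3‑benzoate/C4‑hydroxyl pair lies next to the ring alkene C1=C2 (C3 is allylic), which is the signature of a 3,4‑oxirane opened at C3; the trans C5/C6 diol can be held as a trans‑fused dioxolane ring that locks the half‑chair and so dictates the oxirane face.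
4. 14 ⇐ (Z)‑enoate 11 (hydride reduction, Corey–Kim bromination, oxidation); 11 ⇐ ynoate 6 + CH2OPMB cuprate (syn carbocupration fixes the Z alkene that brings C3 within reach of C4); 6 ⇐ L‑threitol acetonide 1, which supplies C4–C5–C6–C1 with both carbinol stereocentres.
5. Ring order: dioxolane ring (present in 1) → cyclohexene ring and oxirane ring together (step 10) → oxirane opened (step 11) → dioxolane removed (step 14).

Key step: step 10

Remark: atoms are numbered as in the target ring (C1 carries the CH2O carbon C7, C2 is the olefinic CH, C3 carries the ring benzoate, C4–C6 carry the hydroxyls) and keep these numbers in the open‑chain intermediates; β is the ring face of O‑4 and O‑5 of the target, α the face of O‑3 and O‑6.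

**Step 1**
Reactants: 1 (4S,5S)-2,3-O-isopropylidene-L-threitol
Product: 2 1-O-pivaloyl-2,3-O-isopropylidene-L-threitol
Conditions: t-BuCOCl (0.95 equiv), pyridine, CH2Cl2, −20 to 0 °C
Reagents that add atoms: pivaloyl chloride CC(C)(C)C(Cl)=O
Why: Nucleophilic acyl substitution on a C2‑symmetric diol whose two hydroxyls are homotopic, so mono‑acylation can give only one compound; the pivalate should survive carbonate/methanol, amide base and cuprate and is removed later by the hydride that reduces the enoate.

**Step 2**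
Reactants: 2 1-O-pivaloyl-2,3-O-isopropylidene-L-threitol
Product: 3 4-O-pivaloyl-2,3-O-isopropylidene-L-threose
Conditions: TEMPO (cat.), PhI(OAc)2, CH2Cl2, 20 °C
Reagents that add atoms: none
Why: Oxoammonium‑mediated (TEMPO) oxidation of the primary alcohol should stop at the aldehyde under non‑basic conditions, so the α‑alkoxy stereocentre is not epimerised.

**Step 3**
Reactants: 3 4-O-pivaloyl-2,3-O-isopropylidene-L-threose
Product: 4 [(4S,5S)-5-ethynyl-2,2-dimethyl-1,3-dioxolan-4-yl]methyl pivalate
Conditions: dimethyl (1-diazo-2-oxopropyl)phosphonate, K2CO3, MeOH, 0 to 20 °C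
Reagents that add atoms: dimethyl (1-diazo-2-oxopropyl)phosphonate CC(=O)C(=[N+]=[N-])P(=O)(OC)OC
Why: Seyferth–Gilbert homologation with the Ohira–Bestmann reagent converts the aldehyde into the terminal alkyne under mild carbonate conditions that the hindered pivalate tolerates; the trans‑dioxolane is the more stable arrangement, so α‑epimerisation is not expected to erode the stereocentre.

**Step 4**
Reactants: 4 [(4S,5S)-5-ethynyl-2,2-dimethyl-1,3-dioxolan-4-yl]methyl pivalate
Product: 6 methyl 3-[(4S,5S)-2,2-dimethyl-5-(pivaloyloxymethyl)-1,3-dioxolan-4-yl]prop-2-ynoate, via lithium acetylide 5 (not isolated)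
Conditions: LiN(i-Pr)2, THF, −78 °C; then ClCO2Me, −78 to −40 °C
Reagents that add atoms: methyl chloroformate COC(Cl)=O
Why: Deprotonation of the terminal alkyne by the non‑nucleophilic amide base (which does not attack the pivalate) and C‑acylation of the acetylide with the chloroformate is the standard ynoate synthesis.

**Step 5**
Reactants: 7 tributyl(iodomethyl)stannane
Product: 8 tributyl{[(4-methoxybenzyl)oxy]methyl}stannane
Conditions: 4-MeOC6H4CH2OH, NaH, THF/DMF, 0 to 20 °C
Reagents that add atoms: 4-methoxybenzyl alcohol COc1ccc(CO)cc1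
Why: Williamson ether synthesis, SN2 displacement of the primary iodide next to tin by the sodium alkoxide, is the usual way to α‑alkoxymethylstannanes.

**Step 6**
Reactants: 6 methyl 3-[(4S,5S)-2,2-dimethyl-5-(pivaloyloxymethyl)-1,3-dioxolan-4-yl]prop-2-ynoate; 8 tributyl{[(4-methoxybenzyl)oxy]methyl}stannane
Product: 11 methyl (2Z)-3-[(4S,5S)-2,2-dimethyl-5-(pivaloyloxymethyl)-1,3-dioxolan-4-yl]-4-[(4-methoxybenzyl)oxy]but-2-enoate, via alkoxymethyllithium 9 (not isolated), via lithium cuprate 10 (not isolated)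
Conditions: 8 (2.2 equiv), n-BuLi, THF, −78 °C; CuBr·SMe2 (1.1 equiv), −78 °C; then 6, −78 °C; aqueous NH4Cl added at −78 °C
Reagents that add atoms: none
Why: Tin–lithium exchange gives the α‑alkoxymethyllithium, whose Gilman cuprate should add syn across the ynoate (conjugate carbocupration) so that cold protonation leaves the new CH2OPMB group cis to H‑2 and the ester carbon C3 cis to the dioxolane carbon C6, the Z geometry the ring closure needs.

**Step 7**
Reactants: 11 methyl (2Z)-3-[(4S,5S)-2,2-dimethyl-5-(pivaloyloxymethyl)-1,3-dioxolan-4-yl]-4-[(4-methoxybenzyl)oxy]but-2-enoate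
Product: 12 (2Z)-3-[(4S,5S)-5-(hydroxymethyl)-2,2-dimethyl-1,3-dioxolan-4-yl]-4-[(4-methoxybenzyl)oxy]but-2-en-1-ol
Conditions: i-Bu2AlH (5 equiv), CH2Cl2, −78 to 0 °C; aqueous KNaC4H4O6 work-up
Reagents that add atoms: none
Why: Hydride reduction with DIBAL-H takes the conjugated ester to the allylic alcohol by 1,2‑reduction and cleaves the pivalate in the same operation, without touching the alkene geometry, the PMB ether or the acetonide.

**Step 8**
Reactants: 12 (2Z)-3-[(4S,5S)-5-(hydroxymethyl)-2,2-dimethyl-1,3-dioxolan-4-yl]-4-[(4-methoxybenzyl)oxy]but-2-en-1-ol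
Product: 13 [(4S,5S)-5-{(2Z)-4-bromo-1-[(4-methoxybenzyl)oxy]but-2-en-2-yl}-2,2-dimethyl-1,3-dioxolan-4-yl]methanol
Conditions: N-bromosuccinimide, Me2S, CH2Cl2, −20 °C; then 12, −20 to 0 °C; aqueous work-up without base
Reagents that add atoms: N-bromosuccinimide O=C1CCC(=O)N1Br
Why: Corey–Kim halogenation, in which both hydroxyls form alkoxysulfonium ions but only the allylic one is displaced by bromide (SN2), while the saturated one should return the alcohol on aqueous work-up, so no protecting group is needed to tell C3 from C4.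

**Step 9**
Reactants: 13 [(4S,5S)-5-{(2Z)-4-bromo-1-[(4-methoxybenzyl)oxy]but-2-en-2-yl}-2,2-dimethyl-1,3-dioxolan-4-yl]methanol
Product: 14 (4R,5S)-5-{(2Z)-4-bromo-1-[(4-methoxybenzyl)oxy]but-2-en-2-yl}-2,2-dimethyl-1,3-dioxolane-4-carbaldehyde
Conditions: TEMPO (cat.), PhI(OAc)2, CH2Cl2, 20 °C; used without storage
Reagents that add atoms: none
Why: The same neutral oxoammonium (TEMPO) oxidation gives the C4 aldehyde without base, so neither the allylic bromide nor the α‑alkoxy stereocentre C5 should suffer.

**Step 10**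
Reactants: 14 (4R,5S)-5-{(2Z)-4-bromo-1-[(4-methoxybenzyl)oxy]but-2-en-2-yl}-2,2-dimethyl-1,3-dioxolane-4-carbaldehyde
Product: 18 3β,4β-epoxy-5β,6α-(isopropylidenedioxy)-1-{[(4-methoxybenzyl)oxy]methyl}cyclohex-1-ene, via sulfonium bromide 15 (not isolated), via sulfonium ylide 16 (not isolated), via betaine 17 (not isolated)
Conditions: tetrahydrothiophene (3 equiv), MeCN, 20 °C; then dilution to 0.005 M, Cs2CO3, −20 to 20 °C
Reagents that add atoms: none
Why: Proposed new method: S‑alkylation of tetrahydrothiophene by the allylic bromide gives sulfonium salt 15; Cs2CO3 removes the acidic allylic S–CH2 proton and the carbanion carbon C3 of ylide 16 adds to the tethered aldehyde carbon C4 to give betaine 17, whose alkoxide then displaces tetrahydrothiophene from C3 with inversion. The closest known reaction types are the Corey–Chaykovsky epoxidation of aldehydes by allylic sulfonium ylides (intermolecular) and the ylide–carbonyl epoxy‑annulations that close a ring and an epoxide together; an allylic ylide closing a carbocycle in this way is the untested part. The cyclohexene ring closes 6‑exo‑trig (the C=O is exocyclic to the forming ring) and the oxirane ring 3‑exo‑tet. C4 is controlled by the trans‑fused dioxolane on C5/C6: it locks the half‑chair so that only the betaine with an axial β‑alkoxide (syn to O‑5) can place O− antiperiplanar to the α‑axial C3–S bond, and the other betaines cannot close and should revert because addition of a semistabilised ylide is reversible. C3 is controlled by the closure itself, since backside displacement puts the oxirane oxygen on the same β face at C3 as at C4. The step needs α‑attack of the ylide (γ‑attack through C1 would give a four‑membered ring), ring closure over oligomerisation (high dilution) and ylide formation without enolisation of the aldehyde (carbonate base, low temperature), and the Z geometry of C1=C2 is what lets C3 reach C4.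

**Step 11**
Reactants: 18 3β,4β-epoxy-5β,6α-(isopropylidenedioxy)-1-{[(4-methoxybenzyl)oxy]methyl}cyclohex-1-ene
Product: 19 3α-benzoyloxy-4β-hydroxy-5β,6α-(isopropylidenedioxy)-1-{[(4-methoxybenzyl)oxy]methyl}cyclohex-1-ene
Conditions: PhCO2H (3 equiv), i-Pr2NEt (1 equiv), toluene, 60 °C
Reagents that add atoms: benzoic acid OC(=O)c1ccccc1
Why: Acid‑assisted SN2 opening of the vinyl oxirane by benzoate should occur at the allylic carbon C3 with inversion (trans‑diaxial, Fürst–Plattner, in the acetonide‑locked half‑chair; SN2′ attack at the fully substituted C1 is disfavoured), which sets the α‑benzoate at C3 and leaves the β‑hydroxyl at C4.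

**Step 12**
Reactants: 19 3α-benzoyloxy-4β-hydroxy-5β,6α-(isopropylidenedioxy)-1-{[(4-methoxybenzyl)oxy]methyl}cyclohex-1-ene
Product: 20 3α-benzoyloxy-4β-hydroxy-1-(hydroxymethyl)-5β,6α-(isopropylidenedioxy)cyclohex-1-ene
Conditions: DDQ, CH2Cl2/pH 7 phosphate buffer, 0 to 20 °C
Reagents that add atoms: none
Why: Oxidative cleavage of the electron‑rich PMB ether by DDQ (single‑electron oxidation, then hydrolysis of the oxocarbenium ion) should leave the benzoate, the acetonide and the alkene untouched under buffered conditions.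

**Step 13**
Reactants: 20 3α-benzoyloxy-4β-hydroxy-1-(hydroxymethyl)-5β,6α-(isopropylidenedioxy)cyclohex-1-ene
Product: 21 [3α-benzoyloxy-4β-hydroxy-5β,6α-(isopropylidenedioxy)cyclohex-1-en-1-yl]methyl benzoate
Conditions: PhCOCl (1.05 equiv), 2,4,6-collidine, CH2Cl2, −40 to −20 °C
Reagents that add atoms: benzoyl chloride O=C(Cl)c1ccccc1
Why: Kinetically controlled acylation should take the primary allylic hydroxyl in preference to the axial secondary C4 hydroxyl flanked by the benzoate and the dioxolane, and the trans‑diaxial O‑3/O‑4 arrangement held by the acetonide prevents acyl migration.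

**Step 14**
Reactants: 21 [3α-benzoyloxy-4β-hydroxy-5β,6α-(isopropylidenedioxy)cyclohex-1-en-1-yl]methyl benzoate
Product: 22 [(3R,4R,5R,6S)-3-benzoyloxy-4,5,6-trihydroxycyclohex-1-en-1-yl]methyl benzoate
Conditions: CF3CO2H/H2O (9:1), 0 °C
Reagents that add atoms: none
Why: Acid‑catalysed acetal hydrolysis should remove the strained trans‑fused acetonide quickly at 0 °C, conditions under which benzoate esters neither hydrolyse nor migrate.

**Compound list**
1 | (4S,5S)-2,3-O-isopropylidene-L-threitol | OC[C@@H]1OC(C)(C)O[C@H]1CO | starting material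
2 | 1-O-pivaloyl-2,3-O-isopropylidene-L-threitol | CC(C)(C)C(=O)OC[C@@H]1OC(C)(C)O[C@H]1CO | intermediate
3 | 4-O-pivaloyl-2,3-O-isopropylidene-L-threose | CC(C)(C)C(=O)OC[C@@H]1OC(C)(C)O[C@H]1C=O | intermediate
4 | [(4S,5S)-5-ethynyl-2,2-dimethyl-1,3-dioxolan-4-yl]methyl pivalate | CC(C)(C)C(=O)OC[C@@H]1OC(C)(C)O[C@H]1C#C | intermediate
5 | lithium acetylide of 4 | CC(C)(C)C(=O)OC[C@@H]1OC(C)(C)O[C@H]1C#C[Li] | intermediate
6 | methyl 3-[(4S,5S)-2,2-dimethyl-5-(pivaloyloxymethyl)-1,3-dioxolan-4-yl]prop-2-ynoate | CC(C)(C)C(=O)OC[C@@H]1OC(C)(C)O[C@H]1C#CC(=O)OC | intermediate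
7 | tributyl(iodomethyl)stannane | CCCC[Sn](CCCC)(CCCC)CI | starting material
8 | tributyl{[(4-methoxybenzyl)oxy]methyl}stannane | CCCC[Sn](CCCC)(CCCC)COCc1ccc(OC)cc1 | intermediate
9 | {[(4-methoxybenzyl)oxy]methyl}lithium | [Li]COCc1ccc(OC)cc1 | intermediate
10 | lithium bis{[(4-methoxybenzyl)oxy]methyl}cuprate | [Li+].COc1ccc(COC[Cu-]COCc2ccc(OC)cc2)cc1 | intermediate
11 | methyl (2Z)-3-[(4S,5S)-2,2-dimethyl-5-(pivaloyloxymethyl)-1,3-dioxolan-4-yl]-4-[(4-methoxybenzyl)oxy]but-2-enoate | CC(C)(C)C(=O)OC[C@@H]1OC(C)(C)O[C@H]1/C(COCc1ccc(OC)cc1)=C\C(=O)OC | intermediate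
12 | (2Z)-3-[(4S,5S)-5-(hydroxymethyl)-2,2-dimethyl-1,3-dioxolan-4-yl]-4-[(4-methoxybenzyl)oxy]but-2-en-1-ol | OC[C@@H]1OC(C)(C)O[C@H]1/C(COCc1ccc(OC)cc1)=C\CO | intermediate
13 | [(4S,5S)-5-{(2Z)-4-bromo-1-[(4-methoxybenzyl)oxy]but-2-en-2-yl}-2,2-dimethyl-1,3-dioxolan-4-yl]methanol | OC[C@@H]1OC(C)(C)O[C@H]1/C(COCc1ccc(OC)cc1)=C\CBr | intermediate
14 | (4R,5S)-5-{(2Z)-4-bromo-1-[(4-methoxybenzyl)oxy]but-2-en-2-yl}-2,2-dimethyl-1,3-dioxolane-4-carbaldehyde | O=C[C@@H]1OC(C)(C)O[C@H]1/C(COCc1ccc(OC)cc1)=C\CBr | intermediate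
15 | 1-{(2Z)-3-[(4S,5R)-5-formyl-2,2-dimethyl-1,3-dioxolan-4-yl]-4-[(4-methoxybenzyl)oxy]but-2-en-1-yl}tetrahydrothiophenium bromide | O=C[C@@H]1OC(C)(C)O[C@H]1/C(COCc1ccc(OC)cc1)=C\C[S+]1CCCC1.[Br-] | intermediate
16 | sulfonium ylide of 15 (carbanion at C3) | O=C[C@@H]1OC(C)(C)O[C@H]1/C(COCc1ccc(OC)cc1)=C\[CH-][S+]1CCCC1 | intermediate
17 | betaine: 3α-(tetrahydrothiophenium-1-yl)-4β-oxido-5β,6α-(isopropylidenedioxy)-1-{[(4-methoxybenzyl)oxy]methyl}cyclohex-1-ene | COc1ccc(COCC2=C[C@@H]([S+]3CCCC3)[C@H]([O-])[C@@H]3OC(C)(C)O[C@@H]23)cc1 | intermediate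
18 | 3β,4β-epoxy-5β,6α-(isopropylidenedioxy)-1-{[(4-methoxybenzyl)oxy]methyl}cyclohex-1-ene | COc1ccc(COCC2=C[C@@H]3O[C@@H]3[C@@H]3OC(C)(C)O[C@@H]23)cc1 | intermediate
19 | 3α-benzoyloxy-4β-hydroxy-5β,6α-(isopropylidenedioxy)-1-{[(4-methoxybenzyl)oxy]methyl}cyclohex-1-ene | COc1ccc(COCC2=C[C@@H](OC(=O)c3ccccc3)[C@H](O)[C@@H]3OC(C)(C)O[C@@H]23)cc1 | intermediate
20 | 3α-benzoyloxy-4β-hydroxy-1-(hydroxymethyl)-5β,6α-(isopropylidenedioxy)cyclohex-1-ene | OCC1=C[C@@H](OC(=O)c2ccccc2)[C@H](O)[C@@H]2OC(C)(C)O[C@@H]12 | intermediate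
21 | [3α-benzoyloxy-4β-hydroxy-5β,6α-(isopropylidenedioxy)cyclohex-1-en-1-yl]methyl benzoate | O=C(OCC1=C[C@@H](OC(=O)c2ccccc2)[C@H](O)[C@@H]2OC(C)(C)O[C@@H]12)c1ccccc1 | intermediate
22 | [(3R,4R,5R,6S)-3-benzoyloxy-4,5,6-trihydroxycyclohex-1-en-1-yl]methyl benzoate | O=C(OCC1=C[C@@H](OC(=O)c2ccccc2)[C@H](O)[C@H](O)[C@H]1O)c1ccccc1 | target

**Step count and risks**

Total step count: 14. Longest linear sequence: 13 steps (steps 1–4 and 6–14; step 5 makes stannane 8 on a side branch).

Steps most likely to fail: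

1. Step 10 (Proposed new method). What may go wrong is unproductive consumption of the ylide: intermolecular epoxidation, [2,3]-sigmatropic rearrangement through the isomeric ring ylide, base‑induced enolisation or β‑elimination of the aldehyde, or betaines that cannot reach the antiperiplanar geometry and only revert.

2. Step 6. What may go wrong is decomposition of the α‑alkoxymethyllithium or its cuprate by Wittig‑type rearrangement before it adds, or equilibration of the alkenylcuprate that erodes the Z geometry. The fallback builds the same trisubstituted alkene by cross‑coupling instead of carbocupration and sets out from 3. Roskamp homologation with methyl diazoacetate and SnCl2 (CH2Cl2) gives the β‑keto ester F1. (E)-selective enol triflation (Tf2O, aqueous Me4NOH, toluene) gives the enol triflate F2, with the triflate trans to the ester. Stille coupling of F2 with stannane 8 (Pd(PPh3)4, CuI, LiCl, DMF) proceeds with retention of alkene geometry and comes back to the route at 11.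

3. Step 13. What may go wrong is incomplete discrimination between the primary and the secondary hydroxyl, with over‑acylation at O‑4. The fallback removes the selectivity question by changing the order of events and sets out from 18. DDQ (buffered CH2Cl2) cleaves the PMB ether to the epoxy alcohol F3. Its only hydroxyl is benzoylated with (PhCO)2O, Et3N and DMAP to give the epoxy benzoate F4. Opening of the oxirane at C3 with PhCO2H/i-Pr2NEt (toluene, 60 °C) then comes back to the route at 21.

**Further compounds**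
F1 | step 6 | methyl 3-[(4R,5S)-2,2-dimethyl-5-(pivaloyloxymethyl)-1,3-dioxolan-4-yl]-3-oxopropanoate | CC(C)(C)C(=O)OC[C@@H]1OC(C)(C)O[C@H]1C(=O)CC(=O)OC
F2 | step 6 | methyl (2E)-3-[(4R,5S)-2,2-dimethyl-5-(pivaloyloxymethyl)-1,3-dioxolan-4-yl]-3-(trifluoromethylsulfonyloxy)prop-2-enoate | CC(C)(C)C(=O)OC[C@@H]1OC(C)(C)O[C@H]1/C(OS(=O)(=O)C(F)(F)F)=C\C(=O)OC
F3 | step 13 | 3β,4β-epoxy-1-(hydroxymethyl)-5β,6α-(isopropylidenedioxy)cyclohex-1-ene | OCC1=C[C@@H]2O[C@@H]2[C@@H]2OC(C)(C)O[C@@H]12
F4 | step 13 | [3β,4β-epoxy-5β,6α-(isopropylidenedioxy)cyclohex-1-en-1-yl]methyl benzoate | O=C(OCC1=C[C@@H]2O[C@@H]2[C@@H]2OC(C)(C)O[C@@H]12)c1ccccc1
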